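The seven-membered ring (guaiane numbering: C1, C5–C10) hides a cyclohepta-1,4-diene: the C1=C10 alkene and, at the enol-ether level, C7=C8 flank the C9 methylene. Everything rests on cutting this ring into a three-carbon unit C10–C1–C5 and a four-carbon unit C6–C9. A rhodium vinylcarbenoid from a (3S)-3-methylcyclopentenyl diazoacetate and 2-silyloxybutadiene combine by tandem cyclopropanation/Cope rearrangement. In one operation this forms C9–C10 and C5–C6, sets C5 under catalyst control and delivers a regiodefined C7=C8 silyl enol ether. The ester becomes the C10 methyl; Mukaiyama aldol with acetone, directed reduction and acylation with a protected p-coumaric acid complete the target.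

Key step: step 5

Remark on numbering: bicyclic compounds are discussed with guaiane numbering (C1 and C5 ring fusion; C2–C4 complete the five-membered ring, C15 methyl on C4; C6–C10 complete the seven-membered ring, C11–C13 carbinol unit on C7, oxygen on C8, C14 methyl on C10); the target is 4S,5S,7S,8S.

Assumption: the sense of induction is taken as (S)-p-tol-BINAP giving the (S) β-carbon in step 2 and Rh2(R-DOSP)4 giving the (1R,2S)-cyclopropane 11 in step 5 (the spatial sense of the established model for this catalyst); if either sense is the opposite, the mirror-image ligand is used and nothing else changes.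

Step 1
Reactants: 1 but-3-en-2-one
Product: 2 2-(tert-butyldimethylsilyloxy)buta-1,3-diene
Conditions: TBSOTf, Et3N, Et2O, 0 °C
Reagents that add atoms: tert-butyldimethylsilyl trifluoromethanesulfonate, CC(C)(C)[Si](C)(C)OS(=O)(=O)C(F)(F)F
Why: Soft enolisation of the methyl ketone and O-silylation (silyl enol ether formation with a silyl triflate and an amine) gives the 2-silyloxydiene; no stereocenter is formed.

Step 2
Reactants: 3 3-methylcyclopent-2-en-1-one
Product: 6 (3S)-3-methylcyclopent-1-en-1-yl trifluoromethanesulfonate, via bis(enoxy)diphenylsilane 4 (not isolated), via lithium enolate 5 (not isolated)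
Conditions: CuCl (5 mol %), NaOtBu (5 mol %), (S)-p-tol-BINAP (5 mol %), Ph2SiH2 (0.55 equiv), toluene, 0 °C; then MeLi, THF, 0 °C; then PhNTf2, −78 to 0 °C
Reagents that add atoms: N-phenylbis(trifluoromethanesulfonimide), O=S(=O)(N(c1ccccc1)S(=O)(=O)C(F)(F)F)C(F)(F)F
Why: A copper hydride asymmetric conjugate reduction sets the methyl-bearing stereocenter (later C4) by ligand control and gives the enol silane regiospecifically toward that carbon; silicon–lithium exchange and O-triflation of the non-equilibrating enolate then fix a C=C position that 3-methylcyclopentanone itself could not provide selectively.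

Step 3
Reactants: 6 (3S)-3-methylcyclopent-1-en-1-yl trifluoromethanesulfonate, 7 methyl bromoacetate
Product: 9 methyl 2-[(3S)-3-methylcyclopent-1-en-1-yl]acetate, via bromo(2-methoxy-2-oxoethyl)zinc 8 (not isolated)
Conditions: Zn dust (TMSCl-activated), THF, 40 °C; then 6, Pd(PPh3)4 (5 mol %), THF, 60 °C
Reagents that add atoms: none
Why: Negishi-type palladium-catalysed coupling of a Reformatsky zinc enolate with an enol triflate gives the β,γ-unsaturated ester without moving the double bond or touching the allylic stereocenter.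

Step 4
Reactants: 9 methyl 2-[(3S)-3-methylcyclopent-1-en-1-yl]acetate
Product: 10 methyl 2-diazo-2-[(3S)-3-methylcyclopent-1-en-1-yl]acetate
Conditions: p-ABSA, DBU, MeCN, 0 to 23 °C; used without storage
Reagents that add atoms: 4-acetamidobenzenesulfonyl azide, CC(=O)Nc1ccc(cc1)S(=O)(=O)N=[N+]=[N-]
Why: Regitz diazo transfer to the CH2 group activated by both the ester and the alkene is the standard entry to vinyldiazoacetates; the stereocenter carries no acidic hydrogen and is untouched.

Step 5
Reactants: 10 methyl 2-diazo-2-[(3S)-3-methylcyclopent-1-en-1-yl]acetate, 2 2-(tert-butyldimethylsilyloxy)buta-1,3-diene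
Product: 12 methyl (3S,3aS)-6-(tert-butyldimethylsilyloxy)-3-methyl-1,2,3,3a,4,7-hexahydroazulene-8-carboxylate, via cis-divinylcyclopropane 11 (not isolated)
Conditions: 10 added slowly to 2 (3 equiv) and Rh2(R-DOSP)4 (1 mol %), hexanes, −40 to 23 °C; then 50 °C
Reagents that add atoms: none
Why: Rh2(R-DOSP)4 (dirhodium tetrakis[(R)-N-(4-dodecylbenzenesulfonyl)prolinate]) converts 10 with loss of N2 into a donor/acceptor rhodium vinylcarbenoid that cyclopropanates the silyl enol ether alkene of 2 (bonds C9–C10 and C8–C10), placing the vinyl group of the diene cis to the cyclopentenyl group. The cis-divinylcyclopropane 11 then undergoes a Cope rearrangement through the obligatory boat transition state, forming C5–C6 and breaking C8–C10; this is the tandem cyclopropanation/Cope rearrangement, the formal [4+3] cycloaddition of vinylcarbenoids with dienes. The transient three-membered ring closes by carbene [2+1] addition and the seven-membered ring closes in the [3,3]-sigmatropic step, which can only give the two cis ring alkenes C1=C10 and C7=C8. C5 is the only new stereocenter that survives: the catalyst chooses the face of the carbenoid carbon (the configuration of C8 and C10 in 11) and the boat geometry relays it stereospecifically to C5, so the C5–C6 bond forms cis to the C4 methyl group, against the preference of the substrate. Regioselectivity requires attack on the oxygenated alkene, which the silyloxy group secures by stabilising positive charge at C8 in the asynchronous transition state. A substituted vinyl terminus and a hydrocarbon solvent disfavour vinylogous attack and zwitterionic [3+2] annulation.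

Step 6
Reactants: 12 methyl (3S,3aS)-6-(tert-butyldimethylsilyloxy)-3-methyl-1,2,3,3a,4,7-hexahydroazulene-8-carboxylate
Product: 13 [(3S,3aS)-6-(tert-butyldimethylsilyloxy)-3-methyl-1,2,3,3a,4,7-hexahydroazulen-8-yl]methanol
Conditions: iBu2AlH (DIBAL-H, 2.5 equiv), CH2Cl2, −78 °C; aqueous potassium sodium tartrate
Reagents that add atoms: none
Why: DIBAL-H 1,2-reduction of the tetrasubstituted enoate gives the primary allylic alcohol; the silyl enol ether is inert to the hydride and to the neutral work-up.

Step 7
Reactants: 13 [(3S,3aS)-6-(tert-butyldimethylsilyloxy)-3-methyl-1,2,3,3a,4,7-hexahydroazulen-8-yl]methanol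
Product: 15 (3S,3aS)-6-(tert-butyldimethylsilyloxy)-3,8-dimethyl-1,2,3,3a,4,7-hexahydroazulene, via allylic methanesulfonate 14 (not isolated)
Conditions: MsCl, Et3N, THF, −40 °C; then LiEt3BH, −40 to 0 °C
Reagents that add atoms: none
Why: Sulfonate activation and SN2 hydride displacement (deoxygenation of a primary allylic alcohol) turn C14 into the methyl group; SN2′ delivery would have to occur at the fully substituted C1, so the C1=C10 alkene should stay in place.

Step 8
Reactants: 15 (3S,3aS)-6-(tert-butyldimethylsilyloxy)-3,8-dimethyl-1,2,3,3a,4,7-hexahydroazulene, 16 acetone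
Product: 17 (3S,3aS,5R)-5-(2-hydroxypropan-2-yl)-3,8-dimethyl-2,3,3a,4,5,7-hexahydroazulen-6(1H)-one
Conditions: TiCl4 (1.1 equiv), CH2Cl2, −78 °C; then aq. NaHCO3 at −78 °C
Reagents that add atoms: none
Why: Mukaiyama aldol addition of the regiodefined silyl enol ether to TiCl4-activated acetone forms C7–C11 only at C7 (the free ketone would enolise toward allylic C9). The side chain should end pseudo-equatorial, cis-1,3 to the C5–C4 bond (H5 and H7 cis), in the six-membered titanium chelate; this is also the more stable α-epimer, and the cold neutral quench avoids retro-aldol and alkene conjugation.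

Step 9
Reactants: 17 (3S,3aS,5R)-5-(2-hydroxypropan-2-yl)-3,8-dimethyl-2,3,3a,4,5,7-hexahydroazulen-6(1H)-one
Product: 18 (3S,3aS,5S,6S)-5-(2-hydroxypropan-2-yl)-3,8-dimethyl-1,2,3,3a,4,5,6,7-octahydroazulen-6-ol
Conditions: Me4NBH(OAc)3, MeCN/AcOH (1:1), −30 °C
Reagents that add atoms: none
Why: Evans–Saksena directed reduction: the C11 hydroxyl exchanges onto boron and delivers hydride intramolecularly to the carbonyl face on which the C7 side chain sits, so the new C8 hydroxyl is trans to the side chain (8S); axial attack of a small hydride would give the same equatorial alcohol.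

Step 10
Reactants: 18 (3S,3aS,5S,6S)-5-(2-hydroxypropan-2-yl)-3,8-dimethyl-1,2,3,3a,4,5,6,7-octahydroazulen-6-ol, 19 (E)-3-(4-acetoxyphenyl)prop-2-enoic acid
Product: 20 (3S,3aS,5S,6S)-5-(2-hydroxypropan-2-yl)-3,8-dimethyl-1,2,3,3a,4,5,6,7-octahydroazulen-6-yl (E)-3-(4-acetoxyphenyl)prop-2-enoate
Conditions: DCC, DMAP (cat.), CH2Cl2, 0 to 23 °C
Reagents that add atoms: none
Why: Steglich esterification acylates only the secondary C8 hydroxyl (the tertiary C11 hydroxyl is inert under carbodiimide/DMAP conditions), with retention at C8 and an unchanged E-alkene.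

Step 11
Reactants: 20 (3S,3aS,5S,6S)-5-(2-hydroxypropan-2-yl)-3,8-dimethyl-1,2,3,3a,4,5,6,7-octahydroazulen-6-yl (E)-3-(4-acetoxyphenyl)prop-2-enoate
Product: 21 (3S,3aS,5S,6S)-5-(2-hydroxypropan-2-yl)-3,8-dimethyl-1,2,3,3a,4,5,6,7-octahydroazulen-6-yl (E)-3-(4-hydroxyphenyl)prop-2-enoate
Conditions: K2CO3 (0.2 equiv), MeOH, 0 °C
Reagents that add atoms: none
Why: Base-catalysed methanolysis cleaves the activated aryl acetate much faster than the hindered alkyl cinnamate, so the phenol should be released without transesterification of the C8 ester.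

Compound list
1 | but-3-en-2-one | CC(=O)C=C | starting material
2 | 2-(tert-butyldimethylsilyloxy)buta-1,3-diene | C=CC(=C)O[Si](C)(C)C(C)(C)C | intermediate
3 | 3-methylcyclopent-2-en-1-one | CC1=CC(=O)CC1 | starting material
4 | bis{[(3S)-3-methylcyclopent-1-en-1-yl]oxy}diphenylsilane | C[C@H]1CCC(O[Si](c2ccccc2)(c2ccccc2)OC2=C[C@@H](C)CC2)=C1 | intermediate
5 | lithium (3S)-3-methylcyclopent-1-en-1-olate | C[C@H]1CCC([O-])=C1.[Li+] | intermediate
6 | (3S)-3-methylcyclopent-1-en-1-yl trifluoromethanesulfonate | C[C@H]1CCC(OS(=O)(=O)C(F)(F)F)=C1 | intermediate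
7 | methyl bromoacetate | COC(=O)CBr | starting material
8 | bromo(2-methoxy-2-oxoethyl)zinc | COC(=O)C[Zn]Br | intermediate
9 | methyl 2-[(3S)-3-methylcyclopent-1-en-1-yl]acetate | COC(=O)CC1=C[C@@H](C)CC1 | intermediate
10 | methyl 2-diazo-2-[(3S)-3-methylcyclopent-1-en-1-yl]acetate | COC(=O)C(=[N+]=[N-])C1=C[C@@H](C)CC1 | intermediate
11 | methyl (1R,2S)-2-(tert-butyldimethylsilyloxy)-2-ethenyl-1-[(3S)-3-methylcyclopent-1-en-1-yl]cyclopropane-1-carboxylate | COC(=O)[C@@]1(C2=C[C@@H](C)CC2)C[C@]1(O[Si](C)(C)C(C)(C)C)C=C | intermediate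
12 | methyl (3S,3aS)-6-(tert-butyldimethylsilyloxy)-3-methyl-1,2,3,3a,4,7-hexahydroazulene-8-carboxylate | COC(=O)C1=C2CC[C@H](C)[C@@H]2CC=C(O[Si](C)(C)C(C)(C)C)C1 | intermediate
13 | [(3S,3aS)-6-(tert-butyldimethylsilyloxy)-3-methyl-1,2,3,3a,4,7-hexahydroazulen-8-yl]methanol | OCC1=C2CC[C@H](C)[C@@H]2CC=C(O[Si](C)(C)C(C)(C)C)C1 | intermediate
14 | [(3S,3aS)-6-(tert-butyldimethylsilyloxy)-3-methyl-1,2,3,3a,4,7-hexahydroazulen-8-yl]methyl methanesulfonate | CS(=O)(=O)OCC1=C2CC[C@H](C)[C@@H]2CC=C(O[Si](C)(C)C(C)(C)C)C1 | intermediate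
15 | (3S,3aS)-6-(tert-butyldimethylsilyloxy)-3,8-dimethyl-1,2,3,3a,4,7-hexahydroazulene | CC1=C2CC[C@H](C)[C@@H]2CC=C(O[Si](C)(C)C(C)(C)C)C1 | intermediate
16 | acetone | CC(C)=O | starting material
17 | (3S,3aS,5R)-5-(2-hydroxypropan-2-yl)-3,8-dimethyl-2,3,3a,4,5,7-hexahydroazulen-6(1H)-one | CC1=C2CC[C@H](C)[C@@H]2C[C@H](C(C)(C)O)C(=O)C1 | intermediate
18 | (3S,3aS,5S,6S)-5-(2-hydroxypropan-2-yl)-3,8-dimethyl-1,2,3,3a,4,5,6,7-octahydroazulen-6-ol | CC1=C2CC[C@H](C)[C@@H]2C[C@H](C(C)(C)O)[C@@H](O)C1 | intermediate
19 | (E)-3-(4-acetoxyphenyl)prop-2-enoic acid | CC(=O)Oc1ccc(/C=C/C(=O)O)cc1 | starting material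
20 | (3S,3aS,5S,6S)-5-(2-hydroxypropan-2-yl)-3,8-dimethyl-1,2,3,3a,4,5,6,7-octahydroazulen-6-yl (E)-3-(4-acetoxyphenyl)prop-2-enoate | CC1=C2CC[C@H](C)[C@@H]2C[C@H](C(C)(C)O)[C@@H](OC(=O)/C=C/c2ccc(OC(C)=O)cc2)C1 | intermediate
21 | (3S,3aS,5S,6S)-5-(2-hydroxypropan-2-yl)-3,8-dimethyl-1,2,3,3a,4,5,6,7-octahydroazulen-6-yl (E)-3-(4-hydroxyphenyl)prop-2-enoate | CC1=C2CC[C@H](C)[C@@H]2C[C@H](C(C)(C)O)[C@@H](OC(=O)/C=C/c2ccc(O)cc2)C1 | target

Total step count: 11
Longest linear sequence: 10 steps (3 to 21 through steps 2–11); step 1 is a one-step side branch.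

Steps most likely to fail

Step 5. The catalyst has to override the facial preference imposed by the C4 methyl group, because the C5–C6 bond must form cis to it, so facial selectivity at the carbenoid may be poor. The push–pull cyclopropane may also open to a zwitterion, which would erode C5 or leak into [3+2] annulation. The fallback replaces catalyst control by auxiliary control; it sets out from 9 and comes back at 13. Ester 9 is saponified (LiOH, THF/H2O) to 2-[(3S)-3-methylcyclopent-1-en-1-yl]acetic acid F1. F1 is esterified with (R)-pantolactone (DCC, DMAP) to the pantolactonyl ester F2, and diazo transfer (p-ABSA, DBU) gives the pantolactonyl vinyldiazoacetate F3. Decomposition of F3 with achiral Rh2(OOct)4 (dirhodium tetraoctanoate) in the presence of diene 2 gives, by the same cyclopropanation/Cope sequence, the pantolactonyl cycloadduct F4; here the auxiliary carbonyl shields one face of the carbenoid. LiAlH4 (Et2O, 0 °C) then removes the auxiliary reductively and gives allylic alcohol 13 directly.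

Step 8. The tertiary titanium aldolate may revert (retro-aldol) or lose water under the Lewis acid, and facial selectivity at C7 may be poor with a ketone electrophile and a hindered silyl group. The fallback replaces the open, Lewis-acid-mediated addition by a preformed metal enolate aldol in basic medium; it sets out from 15 and comes back at 17. MeLi (THF, 0 to 23 °C) cleaves the silyl enol ether to the regiodefined lithium enolate F5. Transmetalation with anhydrous CeCl3 at −78 °C gives the dichlorocerium enolate F6, which adds to acetone through a closed chair transition state. The cerium aldolate resists retro-aldol and proton transfer, and quenching at −78 °C gives 17.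

Step 9. Ligand exchange of the tertiary C11 hydroxyl onto boron may be slow, so that undirected hydride delivery gives poor facial selectivity at C8. The fallback makes the other epimer on purpose and inverts it during acylation; it sets out from 17 and comes back at 20. LiBH(s-Bu)3 (THF, −78 °C) attacks the carbonyl face away from the C7 side chain and gives the cis diol, (3S,3aS,5S,6R)-5-(2-hydroxypropan-2-yl)-3,8-dimethyl-1,2,3,3a,4,5,6,7-octahydroazulen-6-ol F7. Mitsunobu esterification of F7 with acid 19 (PPh3, diisopropyl azodicarboxylate, toluene, 0 to 23 °C) inverts C8 and gives ester 20; the tertiary hydroxyl does not react.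

Further compounds
F1 | step 5 | 2-[(3S)-3-methylcyclopent-1-en-1-yl]acetic acid | OC(=O)CC1=C[C@@H](C)CC1
F2 | step 5 | (3R)-4,4-dimethyl-2-oxooxolan-3-yl 2-[(3S)-3-methylcyclopent-1-en-1-yl]acetate | CC1(C)COC(=O)[C@@H]1OC(=O)CC1=C[C@@H](C)CC1
F3 | step 5 | (3R)-4,4-dimethyl-2-oxooxolan-3-yl 2-diazo-2-[(3S)-3-methylcyclopent-1-en-1-yl]acetate | CC1(C)COC(=O)[C@@H]1OC(=O)C(=[N+]=[N-])C1=C[C@@H](C)CC1
F4 | step 5 | (3R)-4,4-dimethyl-2-oxooxolan-3-yl (3S,3aS)-6-(tert-butyldimethylsilyloxy)-3-methyl-1,2,3,3a,4,7-hexahydroazulene-8-carboxylate | CC1(C)COC(=O)[C@@H]1OC(=O)C1=C2CC[C@H](C)[C@@H]2CC=C(O[Si](C)(C)C(C)(C)C)C1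
F5 | step 8 | lithium (3S,3aS)-3,8-dimethyl-1,2,3,3a,4,7-hexahydroazulen-6-olate | CC1=C2CC[C@H](C)[C@@H]2CC=C([O-])C1.[Li+]
F6 | step 8 | dichloro{[(3S,3aS)-3,8-dimethyl-1,2,3,3a,4,7-hexahydroazulen-6-yl]oxy}cerium | CC1=C2CC[C@H](C)[C@@H]2CC=C(O[Ce](Cl)Cl)C1
F7 | step 9 | (3S,3aS,5S,6R)-5-(2-hydroxypropan-2-yl)-3,8-dimethyl-1,2,3,3a,4,5,6,7-octahydroazulen-6-ol | CC1=C2CC[C@H](C)[C@@H]2C[C@H](C(C)(C)O)[C@H](O)C1
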